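All runs are calculated for substances that don't exist; the scatter is artificial.

Time first: you want this flask read at 25 min, and quickly.

in all of them: starting material 1.5 M; initiator 2.5 mol%

| charge | coupling partner | remark | time |
|---|---|---|---|
| zeta | 1.4 equiv | run made earlier |  |
| flask | 1.00 equiv |  | 25 min |

zeta run (percent of the starting material charged)

| time / min | product / % | starting material / % |
|---|---|---|
| 4.00 | 45 | 55 |
| 8.00 | 80 | 21 |
| 12.0 | 103 | 2 |
| 15.0 | 100 | 0 |
| 20.0 | 102 | 3 |

(scatter of a reading: 1.5 percentage points)

- the product standing at 25 min, as a percentage of the starting material charged
- concentration of by-product in solution at 25 min, in percent of saturation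

- the earlier runs were read with a standard deviation of 1.5 percentage points

Over successive intervals of 4.00 min in the zeta run, the starting material keeps 38.2% of itself and then 9.52%, so it shows no steady half-life. The coupling partner, reckoned as charge minus product, keeps 63.2% and then 61.7%, which I read as a pseudo-first-order decay. The zeta reading at 8.00 min puts its half-life at 6.54 min. I carry this half-life of the coupling partner, the time in which one of its molecules has even chances of being used, and I assume that it does not depend on the charge.

Your flask then runs 3.82 half-lives, so a molecule of coupling partner survives with a chance of 7.08%. If each one used makes one product, I commit to 92.9%, which is higher than your forecast of 92%. Your 100% of saturation is, in your words, “only a guess”; the readings give me no solubility, so I take it over.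

The flask gives 93.5% of product, with the by-product in solution at 102% of saturation.

    2 first chain carrier → ended chains (k = 2.00 × 10⁶ L mol⁻¹ s⁻¹)
    coupling partner + first chain carrier → product + second chain carrier (k = 11300 L mol⁻¹ s⁻¹)
    starting material + second chain carrier → by-product + first chain carrier (k = 1.71 × 10⁵ L mol⁻¹ min⁻¹)
    initiator → 2 initiating radical (k = 8.43 × 10⁻⁵ min⁻¹)
    crystals ⇌ by-product, rate k5*(cs5 - [by-product]) while solid is left; crystals form when [by-product] > cs5 (solubility = 1.10 M, k = 0.515 min⁻¹)
    starting material + initiating radical → capped initiator + first chain carrier (k = 3.99 × 10⁵ L mol⁻¹ s⁻¹)

In this flask the step that makes product from the coupling partner has a half-life of 6.3 min at 5.82 min; 25 min is 3.97 times that, and at 25 min 6.5% of the coupling partner stands. In a neighbour flask with 0.250 equiv of coupling partner, read at the same time, the carried 6.54 min gives 23.2% of product; that flask holds 23.4%, with 6.41% of its coupling partner and 77% of its starting material left.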